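Readings and results are simulated with constants of no real substance, noise included.

The constants of this chemistry are not given, so anything used here has to be read from the two earlier runs, south and south-east.

in all of them: starting complex 0.080 M
- south: incoming ligand 0.063 M (fed, over 8.0 min); run made earlier; the fed solution adds 0.10 times the starting volume
- south-east: incoming ligand 0.41 M (fed, over 8.0 min); run made earlier; the fed solution adds 0.10 times the starting volume
- oak: incoming ligand 0.0800 M (fed, over 8.0 min); the fed solution adds 0.10 times the starting volume; time 10 min
- alder: incoming ligand 0.150 M (fed, over 8.0 min); the fed solution adds 0.10 times the starting volume; time 10 min
- elm: incoming ligand 0.300 M (fed, over 8.0 min); the fed solution adds 0.10 times the starting volume; time 10 min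
- maple: incoming ligand 0.600 M (fed, over 8.0 min); the fed solution adds 0.10 times the starting volume; time 10 min

| run | time / min | complex with one exchanged / % |
|---|---|---|
| south | 0.833 | 0 |
| south | 1.50 | 2.0 |
| south | 3.00 | 5.8 |
| south | 5.00 | 8.6 |
| south | 10.0 | 12.7 |
| south-east | 0.833 | 4.6 |
| south-east | 2.50 | 24.1 |
| south-east | 5.00 | 36.4 |
| south-east | 8.00 | 28.8 |
| south-east | 10.0 | 21.0 |

(standard deviation of a reading: 1 percentage point)

* amount of complex with one exchanged at the end, in percent of the starting complex charged for oak, alder, elm, maple, in this order
* how the row runs (falls all the way / rises all the way / rises, then falls / hardly changes / falls, then rises)

- charges are per starting volume, the dose included; the dosed solution carries all of it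
- the earlier runs were read with a standard deviation of 1 percentage point
- "hardly changes" means that all values lie within two and a half points (for a concentration: within two and a half percent of the largest)

Two chemists argue over the row. The first looks at the end readings: south, charged with 0.063 M of incoming ligand, stood at 12.7%, and south-east, charged with 0.41 M, stood higher at 21.0%. More ligand has so far meant more complex with one exchanged, she says, so she expects the row to keep rising.

The second looks at the course of south-east rather than its end. That run read 36.4% at 5.00 min and then fell, so complex with one exchanged is being lost as well as made, and a loss can be counted. In south-east, starting complex is by charge the limiting reagent, and from the end of the feed to the last reading the run fell from 28.8% to 21.0%.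

She takes the natural logarithm of that ratio over the time between the two readings and calls it the net loss rate λ, a reading worth 0.158 min⁻¹. It is a net figure: whatever complex with one exchanged was still being made in that stretch is already set against the loss. Multiplying λ by the time from the end of the feed to sampling, t − tf, gives the net loss count n, the number of turnovers of this net loss in that stretch, here 0.316. A flask whose complex with one exchanged falls at this same net pace after its feed keeps a fraction exp(−n) of what it held when the feed ended, which is 72.9%.

Maple is charged more heavily than south-east, so she expects it to pass its top sooner and to pay this loss for longer, which turns the row down at the high end. Her forecast is 15.5%, 23%, 26% and 15%, a row that rises, then falls, on these grounds: “Low charges are limited by the equilibrium”, while high charges lose complex with one exchanged to a further exchange.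

The simulation gives 13.1%, 19.3%, 21.9% and 16.2%, a row that rises, then falls, so the forecast stands. The first chemist's view has its region too: more ligand gives more below 0.26 M, the charge at which the row turns.

    starting complex + incoming ligand → leaving ligand + complex with one exchanged (k = 0.0610 M⁻¹ s⁻¹)
    complex with one exchanged + incoming ligand ⇌ leaving ligand + complex with two exchanged (K = 0.200, k = 0.0100 M⁻¹ s⁻¹)
    complex with one exchanged → over-reaction product (k = 0.00450 s⁻¹)
    incoming ligand → decomposed reagent (k = 0.00420 s⁻¹)

In oak, the half-life of complex with one exchanged by over-reaction alone is 2.6 min, shorter than the 10 min of the run. At the end of oak, that step uses the complex 54 times as fast as the forward second exchange does. The net count carries over to elm, which held 28.9% at 8.00 min: keeping exp(−n) of that gives 21.1%, against 21.9% in the flask at 10.0 min. Maple held 24.0% at 8.00 min, which the same count brings to 17.5%, against 16.2% at 10.0 min.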